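**Remark on the chemistry:** the single stereocentre of 11 is R at the α-carbon of the lactic acid unit; compound 6 is drawn as the keto acid although it is largely enolised, and carbon monoxide is counted as numbered reactant 9.

## Analysis of the target

Eritrichin 11 is an ester built from two caffeate-derived halves. The acid half is a naphthalene in which ring A (C4a, C5 to C8, C8a) carries hydroxyls at C6 and C7 and ring B (C1 to C4) carries a 3,4-dihydroxyphenyl group at C4 and the carboxyl carbon at C2, with hydrogen at C1 and C3. The alcohol half is (R)-3-(3,4-dihydroxyphenyl)lactic acid, bound through its C2 oxygen, with its own carboxyl free. The only stereocentre is that α-carbon, so there is no relative stereochemistry, but lost configuration cannot be recovered by separating diastereomers. The sensitive groups are three catechols (oxidised in air, faster in base), a free acid, and the ester of a secondary α-hydroxy acid, which can be cleaved and whose α-hydrogen is acidified by the adjacent carboxyl and acyloxy groups. Three things make the synthesis hard: the regiodefined 2,4,6,7-substituted naphthalene, acylation of a hindered and electron-poor secondary alcohol by a naphthoyl unit without racemisation, and unmasking six phenols and an acid at the end while the ester stays intact. The strategy rests on the carbonyl carbon on C2, a one-carbon bridge between C2 of ring B and the lactate oxygen, which can be brought in as 9 if C2 carries an oxygen leaving group. A C2 oxygen in a 1,3-relation to the C4 aryl group is exactly what an arylacetyl/arylalkyne benzannulation delivers.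

## Retrosynthetic reasoning

**11 from 10.** The last operation cuts six O–methyl bonds and the O–tert-butyl bond. Methyl ethers and a tert-butyl ester are chosen because they survive a strong Lewis acid in the ring-forming step and palladium, amine and heat in the coupling, and because one Lewis-acidic dealkylation removes them all. The forward step has to do this without cleaving the naphthoate ester of 10.

**10 from 5, 8 and 9.** Both bonds at the ester carbonyl carbon are cut: C2–carbonyl and carbonyl–oxygen. This is the only place where the two halves meet. Cutting on both sides of the carbonyl turns the naphthalene partner into a phenol derivative (5) instead of a carboxylic acid, so no carboxyl group has to be installed on ring B, protected or activated. The chiral alcohol 8 enters late, onto a fully aromatic partner. The forward reaction must activate only the C2–O bond of 5, insert 9, and let a hindered secondary alcohol capture the acyl–metal intermediate under conditions too mild to epimerise the α-centre.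

**5 from 4.** The S–O bond is cut. Sulfonylation of the lone naphthol hydroxyl of 4 is unambiguous because all other oxygens are methyl ethers.

**4 from 1 and 2.** Ring B is cut at C2–C3 and C4–C4a. Here the acyl carbon of 1 becomes C2, its methylene becomes C1, and its arene becomes ring A. The terminal alkyne carbon of 2 becomes C3 and the internal one becomes C4 with its aryl group. One step from two commercial compounds gives ring B and the whole substitution pattern. The forward reaction needs two regioselective events: acylation of the alkyne at its terminal carbon, and ring closure para to the 3-methoxy group of 1, which places the methoxyls at C6 and C7.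

**8 from 7.** The carbinol C–H bond is cut. The stereocentre is created by asymmetric hydrogenation of the ketone of 7, where the neighbouring ester can chelate the catalyst. A catalytic method is preferred because either enantiomer of the ligand is available.

**7 from 6.** The ester O–C(CH3)3 bond is cut. The tert-butyl group must be introduced under nearly neutral conditions because 6 is an enolisable α-keto acid prone to self-condensation.

## Alternatives that were turned down

**Alternative 1:** Ring B is cut at C4–C4a, and one carboxyl carbon more than the target needs is carried. Diethyl (2E,3E)-2,3-bis(3,4-dimethoxybenzylidene)succinate A2 is treated with a strong sulfonic acid. Protonation of one styrenic double bond gives a benzylic cation, and the electron-rich ring of the other arylidene unit closes onto it to give diethyl trans-1-(3,4-dimethoxyphenyl)-6,7-dimethoxy-1,2-dihydronaphthalene-2,3-dicarboxylate A1 (racemic).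
- For: it follows the probable biogenesis from two caffeate units, and A2 comes from commodity chemicals by Stobbe condensations. The C4 aryl group and the C6/C7 oxygens follow from the symmetry of A2, so on regiochemical security it is at least as strong as the annulation to 4.
- Against: A1 has an ester on the carbon next to the aryl-bearing carbon, where the target has hydrogen (C3). The saturated and the conjugated ester of A1 must be told apart, one hydrolysed and removed by oxidative decarboxylation with aromatisation, and two stereocentres are made only to be erased. Hydrolysis of the remaining ester, activation of a hindered naphthoic acid, acylation of 8 and demethylation follow. This is about eight steps in the longest line against four.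
- Comparison: a classical acylation of 8 is more predictable than a three-component carbonylation. The chosen strategy offers in its place half the step count, no redox corrections and no carboxyl activation.

**Alternative 2:** Ring A is cut at C4a–C5 and C8–C8a. Methyl 3-(3,4-dimethoxyphenyl)-5-iodo-4-(trifluoromethanesulfonyloxy)benzoate A4 is converted into an aryne by iodine–magnesium exchange with a silylmethyl Grignard reagent and loss of triflate. The aryne is trapped in a [4+2] addition by 2,3-dimethoxybuta-1,3-diene A5 to give methyl 4-(3,4-dimethoxyphenyl)-6,7-dimethoxy-5,8-dihydronaphthalene-2-carboxylate A3. Dehydrogenation, ester hydrolysis, esterification with 8 and demethylation would follow.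
- For: A5 is symmetric, so ring A raises no regiochemical question, and here this alternative equals or surpasses the chosen route. The carboxyl carbon is on the ring from the start, and the aryne forms at low temperature.
- Against: A4 is a contiguously substituted benzene that needs regiocontrolled halogenation, a mono-selective cross-coupling and triflation, four or five steps by itself. The magnesium reagent must spare the methyl ester of A4. Acyclic 2,3-dialkoxydienes such as A5 populate the s-cis form poorly, so ene and [2+2] pathways compete. A3 is an acid-labile bis-enol ether that still has to be oxidised. The ester to 8 again needs an activated acid.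
- Comparison: the count approaches ten steps. In the chosen route ring A arrives ready-made in 1 and ring B is closed in one step.

**Alternative 3:** Ring B is cut at C1–C2 and C3–C4 with the ester already in place. Irradiation near 365 nm of 2-(3,4-dimethoxybenzyl)-4,5-dimethoxybenzaldehyde A7 gives a hydroxy-ortho-quinodimethane by hydrogen transfer from the diarylmethane carbon. This diene adds the acrylate tert-butyl (R)-2-(acryloyloxy)-3-(3,4-dimethoxyphenyl)propanoate A8 to give the 1-hydroxy-4-aryl-tetrahydronaphthalene-2-carboxylate A6 as a mixture of isomers. Dehydration and dehydrogenation would lead to 10.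
- For: the hindered ester bond is made by simple acryloylation of 8 to A8, the easiest way possible and clearly stronger than a carbonylation on that point. No metal and no carbon monoxide are needed, and the isomer mixture in A6 does not matter because all three ring stereocentres are flattened.
- Against: A6 is one water and two hydrogens away from the naphthalene. Acid-mediated dehydration and a quinone-type dehydrogenation must be run on a molecule with an acid-labile tert-butyl ester, four electron-rich rings and the stereocentre. The chiral fragment, carried in A8, is exposed to three more steps. A7 needs its own two or three steps, and its aryl-substituted photoenol is more hindered than the usual ortho-methyl cases.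
- Comparison: the longest line is about six steps. In the chosen route the naphthalene is aromatic from the first step and the chiral fragment enters in the penultimate step.

Key step: step 5

## Route

Step 1
Reactants: 1 3,4-dimethoxyphenylacetyl chloride; 2 4-ethynyl-1,2-dimethoxybenzene
Product: 4 4-(3,4-dimethoxyphenyl)-6,7-dimethoxynaphthalen-2-ol, via naphthalen-2(1H)-one tautomer 3 (not isolated)
Conditions: AlCl3 (2.5 equiv), CH2Cl2, −20 °C → rt; then ice/1 M HCl
Reagents that add atoms: none
Why: Friedel–Crafts acylation of the alkyne followed by intramolecular Friedel–Crafts vinylation (the AlCl3-mediated arylacetyl chloride/alkyne benzannulation to 2-naphthols): the acylium ion from 1 adds to the terminal carbon of 2 to give the aryl-stabilised vinyl cation, which closes onto the position para to the 3-methoxy group of the arylacetyl ring. Loss of a proton gives ketone 3, which enolises to the aromatic naphthol 4 with the hydroxyl at C2, the aryl group at C4 and the methoxyls at C6 and C7.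

Step 2
Reactants: 4 4-(3,4-dimethoxyphenyl)-6,7-dimethoxynaphthalen-2-ol
Product: 5 4-(3,4-dimethoxyphenyl)-6,7-dimethoxynaphthalen-2-yl trifluoromethanesulfonate
Conditions: Tf2O (1.2 equiv), pyridine (2 equiv), CH2Cl2, 0 °C
Reagents that add atoms: trifluoromethanesulfonic anhydride, O=S(=O)(OS(=O)(=O)C(F)(F)F)C(F)(F)F
Why: O-sulfonylation of a phenol with triflic anhydride; the naphthol is the only free hydroxyl and pyridine takes up the acid.

Step 3
Reactants: 6 3-(3,4-dimethoxyphenyl)-2-oxopropanoic acid (3,4-dimethoxyphenylpyruvic acid)
Product: 7 tert-butyl 3-(3,4-dimethoxyphenyl)-2-oxopropanoate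
Conditions: tert-butyl 2,2,2-trichloroacetimidate (2 equiv), CH2Cl2/cyclohexane, rt
Reagents that add atoms: tert-butyl 2,2,2-trichloroacetimidate, CC(C)(C)OC(=N)C(Cl)(Cl)Cl
Why: tert-butyl esterification by imidate transfer: the carboxylic acid protonates the imidate and captures the tert-butyl cation, so neither a base nor a strong acid that could set off aldol self-condensation of the enolisable keto acid is present. The less acidic enol hydroxyl should not react without an added catalyst.

Step 4
Reactants: 7 tert-butyl 3-(3,4-dimethoxyphenyl)-2-oxopropanoate
Product: 8 tert-butyl (R)-3-(3,4-dimethoxyphenyl)-2-hydroxypropanoate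
Conditions: [RuCl(p-cymene)((R)-SEGPHOS)]Cl (1 mol %), H2 (30 bar), EtOH, 50 °C
Reagents that add atoms: none
Why: Noyori-type asymmetric hydrogenation of an α-keto ester with a divalent ruthenium–diphosphine catalyst: keto and ester carbonyls chelate the metal and hydride is delivered to one face of the ketone, the face being fixed by the chiral pocket of the biaryl diphosphine. With the R ligand the sense known for simple pyruvates corresponds to the R alcohol here, the arylmethyl group taking the place of methyl; the configuration is to be confirmed at this stage, and the S ligand is equally available should the sense on this substrate prove opposite.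

Step 5
Reactants: 5 4-(3,4-dimethoxyphenyl)-6,7-dimethoxynaphthalen-2-yl trifluoromethanesulfonate; 8 tert-butyl (R)-3-(3,4-dimethoxyphenyl)-2-hydroxypropanoate (1.5 equiv); 9 carbon monoxide
Product: 10 (R)-1-tert-butoxy-3-(3,4-dimethoxyphenyl)-1-oxopropan-2-yl 4-(3,4-dimethoxyphenyl)-6,7-dimethoxy-2-naphthoate
Conditions: Pd(OAc)2 (5 mol %), Xantphos (7.5 mol %), CO (3 bar), iPr2NEt (2.5 equiv), DMAP (20 mol %), 4 Å MS, toluene, 90 °C
Reagents that add atoms: none
Why: Heck-type alkoxycarbonylation of an aryl triflate, a known reaction class, run here with a stoichiometric secondary alcohol in place of the usual excess of methanol. Pd(OAc)2 is reduced in the flask to a zerovalent palladium–Xantphos complex, to which the C2–OTf bond of 5 adds oxidatively; no other bond in 5 or 8 can do so, because aryl methyl ethers and the tert-butyl ester are inert to zerovalent palladium. The cationic arylpalladium species (divalent palladium) takes up 9, and migratory insertion creates the C2–carbonyl bond in a 2-naphthoyl complex. The hydroxyl of 8 then attacks the acyl carbon, directly with the amine as proton acceptor or through the N-acylpyridinium ion that DMAP draws from the metal, which creates the carbonyl–oxygen bond, releases 10 and leaves a palladium hydride that the amine returns to the zerovalent state as its triflate salt. Xantphos, with its wide bite angle, keeps the catalyst active under a few bar of CO and speeds the product-forming step, which matters because a hindered, electron-poor α-hydroxy ester captures the acyl complex slowly. No ring is closed and no stereocentre is made: the R centre of 8 is not a reacting atom, and neither iPr2NEt nor DMAP is basic enough to remove the α-hydrogen of 8 or of 10. The selectivity needed is capture of the acyl complex by 8 rather than by water or by a naphthoxide from triflate cleavage, which dry conditions, molecular sieves, a non-nucleophilic amine and an excess of 8 are meant to secure.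

Step 6
Reactants: 10 (R)-1-tert-butoxy-3-(3,4-dimethoxyphenyl)-1-oxopropan-2-yl 4-(3,4-dimethoxyphenyl)-6,7-dimethoxy-2-naphthoate
Product: 11 eritrichin, (R)-2-{[4-(3,4-dihydroxyphenyl)-6,7-dihydroxy-2-naphthoyl]oxy}-3-(3,4-dihydroxyphenyl)propanoic acid
Conditions: BBr3 (12 equiv), CH2Cl2, −78 → 0 °C; then ice-water; reversed-phase chromatography under argon
Reagents that add atoms: none
Why: Lewis-acid dealkylation: BBr3 binds each aryl ether oxygen and bromide removes the methyl group by SN2 attack, while the tert-butyl ester loses its tert-butyl group by ionisation; hydrolysis of the aryl and acyl borates on work-up gives 11. The naphthoate ester should survive at low temperature because its alkyl–oxygen bond sits at a secondary carbon next to a boron-bound carboxyl, where ionisation is disfavoured and bromide attack is far slower than at methyl; the R centre is not a reacting atom.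

## Compound list

1 | 3,4-dimethoxyphenylacetyl chloride | COc1ccc(CC(=O)Cl)cc1OC | starting material
2 | 4-ethynyl-1,2-dimethoxybenzene | C#Cc1ccc(OC)c(OC)c1 | starting material
3 | 4-(3,4-dimethoxyphenyl)-6,7-dimethoxynaphthalen-2(1H)-one | O=C1Cc2cc(OC)c(OC)cc2C(c2ccc(OC)c(OC)c2)=C1 | intermediate (not isolated)
4 | 4-(3,4-dimethoxyphenyl)-6,7-dimethoxynaphthalen-2-ol | Oc1cc(-c2ccc(OC)c(OC)c2)c2cc(OC)c(OC)cc2c1 | intermediate
5 | 4-(3,4-dimethoxyphenyl)-6,7-dimethoxynaphthalen-2-yl trifluoromethanesulfonate | O=S(=O)(Oc1cc(-c2ccc(OC)c(OC)c2)c2cc(OC)c(OC)cc2c1)C(F)(F)F | intermediate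
6 | 3-(3,4-dimethoxyphenyl)-2-oxopropanoic acid | COc1ccc(CC(=O)C(=O)O)cc1OC | starting material
7 | tert-butyl 3-(3,4-dimethoxyphenyl)-2-oxopropanoate | COc1ccc(CC(=O)C(=O)OC(C)(C)C)cc1OC | intermediate
8 | tert-butyl (R)-3-(3,4-dimethoxyphenyl)-2-hydroxypropanoate | O[C@H](Cc1ccc(OC)c(OC)c1)C(=O)OC(C)(C)C | intermediate
9 | carbon monoxide | [C-]#[O+] | starting material
10 | (R)-1-tert-butoxy-3-(3,4-dimethoxyphenyl)-1-oxopropan-2-yl 4-(3,4-dimethoxyphenyl)-6,7-dimethoxy-2-naphthoate | O=C(O[C@H](Cc1ccc(OC)c(OC)c1)C(=O)OC(C)(C)C)c1cc(-c2ccc(OC)c(OC)c2)c2cc(OC)c(OC)cc2c1 | intermediate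
11 | eritrichin, (R)-2-{[4-(3,4-dihydroxyphenyl)-6,7-dihydroxy-2-naphthoyl]oxy}-3-(3,4-dihydroxyphenyl)propanoic acid | O=C(O[C@H](Cc1ccc(O)c(O)c1)C(=O)O)c1cc(-c2ccc(O)c(O)c2)c2cc(O)c(O)cc2c1 | target

## Step count and least certain steps

Total: 6 steps. Longest linear sequence: 4 steps (1 and 2 → 4 → 5 → 10 → 11, or 6 → 7 → 8 → 10 → 11).

**Step 5 (key step).** The most likely failure is slow capture of the naphthoyl–palladium intermediate by the hindered, electron-poor alcohol. The intermediate would then be diverted by traces of water to the acid, or by β-hydride transfer from a palladium-bound alkoxide of 8 to a reduced arene or aldehyde with oxidation of 8 back to 7. Cleavage of the triflate at sulfur would return 4. Fallback: the carbonylation is separated from the ester formation. From 5, methoxycarbonylation with methanol as co-solvent (Pd(OAc)2, 1,3-bis(diphenylphosphino)propane, CO, Et3N, DMF/MeOH, 70 °C) should give methyl 4-(3,4-dimethoxyphenyl)-6,7-dimethoxy-2-naphthoate F1. Saponification with LiOH in THF/water gives 4-(3,4-dimethoxyphenyl)-6,7-dimethoxy-2-naphthoic acid F2. Steglich esterification of F2 with 8 (EDC·HCl, DMAP, CH2Cl2) rejoins the route at 10. The stereocentre is on the alcohol partner, so activation of the acid cannot racemise it.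

**Step 1.** Intermolecular acylation of the electron-rich rings of 1, 2 or 4 may compete, along with cationic oligomerisation of the alkyne, loss of carbon monoxide from the acylium ion to a stabilised benzylic cation, and partial demethylation of the vicinal methoxyls by AlCl3. All of these would lower the amount of clean naphthol. Fallback: ring B is built by aroylation and aldol condensation instead. From 1, MeMgBr with catalytic Fe(acac)3 in THF at −78 °C gives 1-(3,4-dimethoxyphenyl)propan-2-one F3 (also an article of commerce). Friedel–Crafts aroylation of F3 with 3,4-dimethoxybenzoyl chloride and SnCl4 in CH2Cl2 takes place para to the 3-methoxy group and ortho to the side chain. After a basic aqueous work-up, which opens any 2-benzopyrylium salt formed, it gives 1-[2-(3,4-dimethoxybenzoyl)-4,5-dimethoxyphenyl]propan-2-one F4. NaOH in EtOH at reflux closes ring B by intramolecular aldol condensation of the methyl ketone onto the diaryl ketone; dehydration and enolisation rejoin the route at 4. The benzylic enolate of F4 cannot cyclise productively (it would form a four-membered ring), so only the 4-aryl-2-naphthol can arise.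

**Step 4.** Enantioselectivity may be eroded because 7 is largely enolised and hydrogenation through the enol double bond need not follow the same facial preference as the chelated ketone. The bulky tert-butyl ester may also weaken chelation. The final product has one stereocentre, so the enantiomeric purity must be high here. Fallback: the stereocentre is set by alkene hydrogenation. From 7, Ac2O, pyridine and DMAP give tert-butyl (Z)-2-acetoxy-3-(3,4-dimethoxyphenyl)acrylate F5. Hydrogenation of F5 with [Rh(cod)((R,R)-Et-DuPhos)]BF4 (H2, 4 bar, MeOH), the enol ester counterpart of dehydroamino acid hydrogenation, is expected to give tert-butyl (R)-2-acetoxy-3-(3,4-dimethoxyphenyl)propanoate F6. K2CO3 in MeOH at 0 °C removes the acetate of F6 without touching the tert-butyl ester and rejoins the route at 8.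

**Step 6.** The naphthoate ester may be cleaved by the Lewis acid. Demethylation of six ethers may stop short, and the three catechols may oxidise during work-up. Fallback: methyl is exchanged for benzyl before the coupling, so that the last step becomes a hydrogenolysis. On the naphthalene side, BBr3 on 5, which has no ester and whose triflate tolerates the reagent, gives 4-(3,4-dihydroxyphenyl)-6,7-dihydroxynaphthalen-2-yl trifluoromethanesulfonate F7, and BnBr with K2CO3 in DMF at room temperature then gives 4-[3,4-bis(benzyloxy)phenyl]-6,7-bis(benzyloxy)naphthalen-2-yl trifluoromethanesulfonate F8. On the lactate side, BBr3 on 8 gives (R)-3-(3,4-dihydroxyphenyl)-2-hydroxypropanoic acid F9, and BnBr with K2CO3 in DMF alkylates the carboxylate and the phenoxides of F9 but not the secondary alcohol, to give benzyl (R)-3-[3,4-bis(benzyloxy)phenyl]-2-hydroxypropanoate F10. The conditions of step 5 applied to F8, F10 and 9 give (R)-1-(benzyloxy)-3-[3,4-bis(benzyloxy)phenyl]-1-oxopropan-2-yl 4-[3,4-bis(benzyloxy)phenyl]-6,7-bis(benzyloxy)-2-naphthoate F11. H2 over Pd/C in EtOAc/MeOH removes all seven benzyl groups of F11 and arrives at 11. The naphthalene and the homobenzylic ester C–O bond are not expected to react under these conditions.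

## Further compounds

F1 | step 5 | methyl 4-(3,4-dimethoxyphenyl)-6,7-dimethoxy-2-naphthoate | COC(=O)c1cc(-c2ccc(OC)c(OC)c2)c2cc(OC)c(OC)cc2c1
F2 | step 5 | 4-(3,4-dimethoxyphenyl)-6,7-dimethoxy-2-naphthoic acid | O=C(O)c1cc(-c2ccc(OC)c(OC)c2)c2cc(OC)c(OC)cc2c1
F3 | step 1 | 1-(3,4-dimethoxyphenyl)propan-2-one | CC(=O)Cc1ccc(OC)c(OC)c1
F4 | step 1 | 1-[2-(3,4-dimethoxybenzoyl)-4,5-dimethoxyphenyl]propan-2-one | CC(=O)Cc1cc(OC)c(OC)cc1C(=O)c1ccc(OC)c(OC)c1
F5 | step 4 | tert-butyl (Z)-2-acetoxy-3-(3,4-dimethoxyphenyl)acrylate | CC(=O)O/C(=C\c1ccc(OC)c(OC)c1)C(=O)OC(C)(C)C
F6 | step 4 | tert-butyl (R)-2-acetoxy-3-(3,4-dimethoxyphenyl)propanoate | CC(=O)O[C@H](Cc1ccc(OC)c(OC)c1)C(=O)OC(C)(C)C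
F7 | step 6 | 4-(3,4-dihydroxyphenyl)-6,7-dihydroxynaphthalen-2-yl trifluoromethanesulfonate | O=S(=O)(Oc1cc(-c2ccc(O)c(O)c2)c2cc(O)c(O)cc2c1)C(F)(F)F
F8 | step 6 | 4-[3,4-bis(benzyloxy)phenyl]-6,7-bis(benzyloxy)naphthalen-2-yl trifluoromethanesulfonate | O=S(=O)(Oc1cc(-c2ccc(OCc3ccccc3)c(OCc3ccccc3)c2)c2cc(OCc3ccccc3)c(OCc3ccccc3)cc2c1)C(F)(F)F
F9 | step 6 | (R)-3-(3,4-dihydroxyphenyl)-2-hydroxypropanoic acid | O[C@H](Cc1ccc(O)c(O)c1)C(=O)O
F10 | step 6 | benzyl (R)-3-[3,4-bis(benzyloxy)phenyl]-2-hydroxypropanoate | O[C@H](Cc1ccc(OCc2ccccc2)c(OCc2ccccc2)c1)C(=O)OCc1ccccc1
F11 | step 6 | (R)-1-(benzyloxy)-3-[3,4-bis(benzyloxy)phenyl]-1-oxopropan-2-yl 4-[3,4-bis(benzyloxy)phenyl]-6,7-bis(benzyloxy)-2-naphthoate | O=C(O[C@H](Cc1ccc(OCc2ccccc2)c(OCc2ccccc2)c1)C(=O)OCc1ccccc1)c1cc(-c2ccc(OCc3ccccc3)c(OCc3ccccc3)c2)c2cc(OCc3ccccc3)c(OCc3ccccc3)cc2c1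
A1 | alternative 1 | diethyl trans-1-(3,4-dimethoxyphenyl)-6,7-dimethoxy-1,2-dihydronaphthalene-2,3-dicarboxylate (racemic, one enantiomer drawn) | CCOC(=O)C1=Cc2cc(OC)c(OC)cc2[C@@H](c2ccc(OC)c(OC)c2)[C@@H]1C(=O)OCC
A2 | alternative 1 | diethyl (2E,3E)-2,3-bis(3,4-dimethoxybenzylidene)succinate | CCOC(=O)/C(=C/c1ccc(OC)c(OC)c1)/C(=C\c1ccc(OC)c(OC)c1)C(=O)OCC
A3 | alternative 2 | methyl 4-(3,4-dimethoxyphenyl)-6,7-dimethoxy-5,8-dihydronaphthalene-2-carboxylate | COC(=O)c1cc(-c2ccc(OC)c(OC)c2)c2c(c1)CC(OC)=C(OC)C2
A4 | alternative 2 | methyl 3-(3,4-dimethoxyphenyl)-5-iodo-4-(trifluoromethanesulfonyloxy)benzoate | COC(=O)c1cc(I)c(OS(=O)(=O)C(F)(F)F)c(-c2ccc(OC)c(OC)c2)c1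
A5 | alternative 2 | 2,3-dimethoxybuta-1,3-diene | C=C(OC)C(OC)=C
A6 | alternative 3 | (R)-1-tert-butoxy-3-(3,4-dimethoxyphenyl)-1-oxopropan-2-yl 4-(3,4-dimethoxyphenyl)-1-hydroxy-6,7-dimethoxy-1,2,3,4-tetrahydronaphthalene-2-carboxylate (mixture of isomers at the three ring carbons) | COc1ccc(C2CC(C(=O)O[C@H](Cc3ccc(OC)c(OC)c3)C(=O)OC(C)(C)C)C(O)c3cc(OC)c(OC)cc32)cc1OC
A7 | alternative 3 | 2-(3,4-dimethoxybenzyl)-4,5-dimethoxybenzaldehyde | COc1ccc(Cc2cc(OC)c(OC)cc2C=O)cc1OC
A8 | alternative 3 | tert-butyl (R)-2-(acryloyloxy)-3-(3,4-dimethoxyphenyl)propanoate | C=CC(=O)O[C@H](Cc1ccc(OC)c(OC)c1)C(=O)OC(C)(C)C
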